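**Plan**

1. Retrosynthesis: after removal of fifteen benzyl ethers and two pivalates, the two C2–C1′ (ring B) bonds of the terminal unit T and the middle unit M are cut. This is possible because in these two rings C2 is an acetal-type carbon on O1 next to the oxygen-bearing C3, and ring B lies anti to both O3 and the C4 aryl, so a lactol ester with a participating C3 ester is the natural precursor.
2. Further cuts: C3–O and C4–H of both lactones, then the sp2–sp2 bonds C4(T)–C6(M) and C4(M)–C8(catechin), giving two 4-tosyloxycoumarins and a dimer bromide; last, C4(S)–C6(catechin), giving a flavan-3,4-diol diacetate and 8-bromocatechin (S = the ent-fisetinidol unit on C6).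
3. Forward: ring C of unit S closes first (chalcone epoxide to dihydroflavonol); S is joined to C6 of catechin; coumarin M is attached to C8, coumarin T to C6 of M; both lactones are elaborated together; the two rings B are added last, with no ring closure.
4. Stereochemistry: catechin from the chiral pool; C3 of S from Juliá–Colonna epoxidation, C2 of S by invertive ring closure, C4 of S by acetate participation; C4 of T and M by ligand-controlled CuH reduction; C3 by anti hydroxylation then SN2 inversion; C2 by pivalate participation.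

Key step: step 24

Conventions: α/β refer to the usual flavan drawing (ring A left, O1 at the top, β toward the viewer); a dihydrocoumarin ring is numbered and drawn as the future ring C. In this drawing (+)-catechin is 2α-aryl, 3β-OH and an ent-fisetinidol unit (2S,3R) is 2β-aryl, 3α-OH. D is the 8-yl residue of dimer 14 (14 without Br).

Assumptions: (a) the (R)-DTBM-SEGPHOS–CuH catalyst of step 19 is taken to deliver hydride to the β face of C4; if a model 4-arylcoumarin shows the opposite sense, the (S)-ligand is used. (b) Ketone 15 is taken as a catalogue compound; it is otherwise the acetylation product of 4-chlororesorcinol.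

**Route**

Step 1
Reactants: 1 1-[4-(benzyloxy)-2-hydroxyphenyl]ethanone
Product: 2 1-[4-(benzyloxy)-2-(methoxymethoxy)phenyl]ethanone
Conditions: NaH, MeOCH2Cl, DMF, 0 °C → rt
Reagents that add atoms: chloromethyl methyl ether, COCCl
Why: Williamson O-alkylation of the sodium phenoxide; the MOM acetal is needed because a free 2′-phenol would divert the alkaline peroxide epoxidation of step 3 into Algar–Flynn–Oyamada cyclisation.

Step 2
Reactants: 2 MOM-protected ketone; 3 3,4-bis(benzyloxy)benzaldehyde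
Product: 4 (E)-1-[4-(benzyloxy)-2-(methoxymethoxy)phenyl]-3-[3,4-bis(benzyloxy)phenyl]prop-2-en-1-one
Conditions: KOH (aq.), EtOH/THF, rt
Reagents that add atoms: none
Why: Claisen–Schmidt condensation of the methyl ketone with a non-enolisable aldehyde gives the thermodynamically favoured (E)-enone; MOM and benzyl ethers are inert to aqueous KOH.

Step 3
Reactants: 4 chalcone
Product: 5 [4-(benzyloxy)-2-(methoxymethoxy)phenyl][(2S,3R)-3-[3,4-bis(benzyloxy)phenyl]oxiran-2-yl]methanone (trans-epoxide)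
Conditions: poly-D-leucine, urea–H2O2, DBU, THF, rt
Reagents that add atoms: hydrogen peroxide (as its urea adduct), OO
Why: Juliá–Colonna epoxidation, a polyleucine-templated Weitz–Scheffer addition of hydroperoxide to the enone, gives the trans-epoxide; the D-configured helix is chosen so that Cα (the later C3 of unit S) becomes S and Cβ becomes R.

Step 4
Reactants: 5 epoxy ketone
Product: 6 (2S,3S)-7-(benzyloxy)-2-[3,4-bis(benzyloxy)phenyl]-3-hydroxychroman-4-one (2,3-trans)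
Conditions: conc. HCl, MeOH/THF, 50 °C
Reagents that add atoms: none
Why: acid-catalysed cleavage of the MOM acetal frees the phenol, which opens the epoxide at the dibenzyloxybenzylic carbon (6-endo epoxide-opening cyclisation) with inversion, so C2 becomes S and the 2,3-trans dihydroflavonol results while C3 keeps the configuration set in step 3.

Step 5
Reactants: 6 dihydroflavonol
Product: 7 (2S,3R,4S)-7-(benzyloxy)-2-[3,4-bis(benzyloxy)phenyl]chromane-3,4-diol (2,3-trans-3,4-trans)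
Conditions: NaBH4, MeOH/THF, 0 °C
Reagents that add atoms: none
Why: NaBH4 carbonyl reduction, expected to give mainly the 3,4-trans diol as with other trans-dihydroflavonols; the C4 configuration is of no consequence because C4 is ionised in step 9.

Step 6
Reactants: 7 flavan-3,4-diol
Product: 8 3,4-di-O-acetate of 7 (ring configuration unchanged: 2β-aryl, 3α-OAc, 4β-OAc)
Conditions: Ac2O, pyridine, DMAP (cat.), CH2Cl2, rt
Reagents that add atoms: acetic anhydride, CC(=O)OC(C)=O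
Why: DMAP-catalysed acylation of both secondary alcohols; the benzylic C4 acetate becomes the leaving group and the C3 acetate the participating neighbour for step 9.

Step 7
Reactants: 9 (+)-catechin
Product: 10 (2R,3S)-5,7-bis(benzyloxy)-2-[3,4-bis(benzyloxy)phenyl]chroman-3-ol
Conditions: BnBr, K2CO3, DMF, 0 °C → rt
Reagents that add atoms: benzyl bromide, BrCc1ccccc1
Why: Williamson benzylation with the weak base K2CO3 alkylates only the four phenols, leaves the aliphatic 3-OH free and avoids base-induced epimerisation at C2.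

Step 8
Reactants: 10 tetra-O-benzylcatechin
Product: 11 (2R,3S)-5,7-bis(benzyloxy)-2-[3,4-bis(benzyloxy)phenyl]-8-bromochroman-3-ol
Conditions: NBS, CH2Cl2, −78 °C → rt
Reagents that add atoms: N-bromosuccinimide, O=C1CCC(=O)N1Br
Why: electrophilic aromatic bromination; C8 is the more reactive position of 5,7-dialkoxyflavans toward NBS, and the bromine both blocks C8 in step 9 and serves as the metalation handle in step 15.

Step 9
Reactants: 8 flavan-3,4-diol diacetate; 11 8-bromocatechin tetrabenzyl ether (2 equiv)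
Product: 12 3-O-acetyl-7,3′,4′-tri-O-benzyl-ent-fisetinidol-(4β→6)-5,7,3′,4′-tetra-O-benzyl-8-bromocatechin
Conditions: Me3SiOTf (0.3 equiv), CH2Cl2, −40 → 0 °C
Reagents that add atoms: none
Why: Lewis-acid ionisation of the C4 acetate gives a 7-benzyloxy-stabilised benzylic cation bridged by the C3 acetate, and Friedel–Crafts attack by C6 of 11 (the only free position of its phloroglucinol-type ring A, C8 being bromine-capped) anti to O3 sets C4 of unit S as 4β (3,4-trans).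

Step 10
Reactants: 12 dimer acetate
Product: 13 7,3′,4′-tri-O-benzyl-ent-fisetinidol-(4β→6)-5,7,3′,4′-tetra-O-benzyl-8-bromocatechin
Conditions: K2CO3, MeOH/THF, rt
Reagents that add atoms: none
Why: base-catalysed transesterification removes the secondary acetate; aryl bromide and benzyl ethers are inert.

Step 11
Reactants: 13 dimer diol
Product: 14 3,7,3′,4′-tetra-O-benzyl-ent-fisetinidol-(4β→6)-3,5,7,3′,4′-penta-O-benzyl-8-bromocatechin (D–Br)
Conditions: NaH, BnBr, Bu4NI (cat.), DMF, 0 °C → rt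
Reagents that add atoms: benzyl bromide, BrCc1ccccc1
Why: Williamson etherification of both secondary alkoxides turns every hydroxyl into a benzyl ether, so the organolithium, enolate and hydride steps that follow meet no acidic or acyl group.

Step 12
Reactants: 15 1-(5-chloro-2,4-dihydroxyphenyl)ethanone
Product: 16 1-[4-(benzyloxy)-5-chloro-2-hydroxyphenyl]ethanone
Conditions: BnBr (1.05 equiv), K2CO3, acetone, 56 °C
Reagents that add atoms: benzyl bromide, BrCc1ccccc1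
Why: regioselective Williamson benzylation; the 2-OH is held in a hydrogen bond to the ketone, so only the 4-OH reacts with one equivalent of BnBr.

Step 13
Reactants: 16 chloro ketone
Product: 17 7-(benzyloxy)-6-chloro-4-hydroxy-2H-chromen-2-one
Conditions: NaH, (EtO)2CO, toluene, 100 °C; then aq. HCl
Reagents that add atoms: diethyl carbonate, CCOC(=O)OCC
Why: Claisen condensation of the ketone enolate with diethyl carbonate followed by lactonisation onto the phenoxide builds the 4-hydroxycoumarin ring, the standard route from 2-hydroxyacetophenones.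

Step 14
Reactants: 17 chloro-4-hydroxycoumarin
Product: 18 7-(benzyloxy)-6-chloro-2-oxo-2H-chromen-4-yl 4-methylbenzenesulfonate
Conditions: TsCl, Et3N, CH2Cl2, 0 °C → rt
Reagents that add atoms: 4-toluenesulfonyl chloride, Cc1ccc(cc1)S(Cl)(=O)=O
Why: O-sulfonylation of the vinylogous acid gives an enol tosylate activated for oxidative addition by the lactone carbonyl.

Step 15
Reactants: 14 dimer bromide D–Br; 18 chlorocoumarin tosylate
Product: 21 7-(benzyloxy)-6-chloro-4-D-2H-chromen-2-one, via 8-lithio dimer 19 (not isolated), via dimer-8-ylzinc chloride 20 (not isolated)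
Conditions: n-BuLi, THF, −78 °C; ZnCl2, −78 °C → rt; 18, Pd(PPh3)4 (5 mol %), THF, 60 °C
Reagents that add atoms: none
Why: bromine–lithium exchange and transmetalation give a hindered, non-basic arylzinc that undergoes Negishi coupling with the 4-tosyloxycoumarin (established for this electrophile class); Pd(PPh3)4 inserts into the activated C4–OTs bond but not into the electron-rich aryl C–Cl bond, and no stereocentre forms (rotamers about the new C4–C8 bond are of no consequence).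

Step 16
Reactants: 1 1-[4-(benzyloxy)-2-hydroxyphenyl]ethanone
Product: 22 7-(benzyloxy)-4-hydroxy-2H-chromen-2-one
Conditions: NaH, (EtO)2CO, toluene, 100 °C; then aq. HCl
Reagents that add atoms: diethyl carbonate, CCOC(=O)OCC
Why: Claisen condensation with diethyl carbonate and lactonisation, as in step 13.

Step 17
Reactants: 22 4-hydroxycoumarin
Product: 23 7-(benzyloxy)-2-oxo-2H-chromen-4-yl 4-methylbenzenesulfonate
Conditions: TsCl, Et3N, CH2Cl2, 0 °C → rt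
Reagents that add atoms: 4-toluenesulfonyl chloride, Cc1ccc(cc1)S(Cl)(=O)=O
Why: O-sulfonylation of the vinylogous acid, as in step 14.

Step 18
Reactants: 21 6-chloro-4-D-coumarin; 23 coumarin tosylate
Product: 25 7-(benzyloxy)-6-[7-(benzyloxy)-2-oxo-2H-chromen-4-yl]-4-D-2H-chromen-2-one, via pinacol boronate 24 (not isolated)
Conditions: B2pin2, Pd2(dba)3 (2 mol %), XPhos (8 mol %), KOAc, 1,4-dioxane, 100 °C; then 23, K3PO4 (aq.), 80 °C
Reagents that add atoms: none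
Why: Miyaura borylation of the aryl chloride under Pd/XPhos followed in the same flask by Suzuki–Miyaura coupling of the boronate with enol tosylate 23; any coumarin opened by the aqueous base recloses on acidic work-up.

Step 19
Reactants: 25 bis-coumarin
Product: 26 7-(benzyloxy)-6-[7-(benzyloxy)-2-oxochroman-4-yl]-4-D-chroman-2-one with both C4–H β (4α-aryl in each lactone ring)
Conditions: Cu(OAc)2·H2O (10 mol %), (R)-DTBM-SEGPHOS (10 mol %), (EtO)2MeSiH, t-BuOH, toluene, rt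
Reagents that add atoms: none
Why: asymmetric conjugate reduction of 4-arylcoumarins by bisphosphine-ligated CuH (known for this substrate class); hydride is delivered to C4 of each enoate under control of the chiral ligand, setting both C4 centres with H β and the aryl group α, while t-BuOH protonates the copper enolate and the lactone carbonyls and benzyl ethers are left alone.

Step 20
Reactants: 26 bis-dihydrocoumarin
Product: 27 3β,3β-dihydroxy derivative of 26 (3-OH trans to the C4 aryl in each lactone ring)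
Conditions: KN(SiMe3)2, THF, −78 °C; 2-(phenylsulfonyl)-3-phenyloxaziridine, −78 °C; aq. NH4Cl
Reagents that add atoms: 2-(phenylsulfonyl)-3-phenyloxaziridine, O=S(=O)(c1ccccc1)N1OC1c1ccccc1
Why: electrophilic hydroxylation of the two potassium lactone enolates by the N-sulfonyloxaziridine; oxygen is transferred to the enolate face anti to the pseudo-axial C4 aryl group, giving 3β-OH (3,4-trans) in both rings.

Step 21
Reactants: 27 bis(3β-hydroxy lactone)
Product: 29 3α,3α-bis(pivaloyloxy) analogue of 26 (3-O cis to the C4 aryl in each lactone ring), via bis-triflate 28 (not isolated)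
Conditions: Tf2O, pyridine, CH2Cl2, −40 °C; then CsO2CCMe3, DMF, 0 °C → rt
Reagents that add atoms: cesium pivalate, [Cs+].CC(C)(C)C([O-])=O
Why: triflation followed by SN2 displacement with carboxylate (Walden inversion at a carbonyl-activated carbon, as established for α-triflyloxy lactones) converts 3β-OH into 3α-OPiv, cis to the C4 aryl; H4 is syn to the leaving group, so anti-elimination to the coumarin is not available.

Step 22
Reactants: 29 bis(3α-pivaloyloxy lactone)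
Product: 31 bis(2-O-acetyl-3-O-pivaloyl lactol) of 29 (each lactone C=O now CH–OAc as C2 anomers; 3α-OPiv; 4α-aryl), via bis(aluminium lactolate) 30 (not isolated)
Conditions: i-Bu2AlH, CH2Cl2, −78 °C; then pyridine, DMAP, Ac2O, −78 → 0 °C
Reagents that add atoms: acetic anhydride, CC(=O)OC(C)=O
Why: reductive acetylation; i-Bu2AlH adds once to the activated aryl-lactone carbonyl at −78 °C to give a stable aluminium hemiacetal that is acetylated in the same flask, while the hindered, less electrophilic pivalates survive; the C2 anomer mixture is of no consequence for step 24.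

Step 23
Reactants: 32 1,2-bis(benzyloxy)-4-bromobenzene
Product: 34 [3,4-bis(benzyloxy)phenyl]zinc bromide, via 3,4-bis(benzyloxy)phenyllithium 33 (not isolated)
Conditions: n-BuLi, toluene/n-Bu2O, −20 °C; ZnBr2, n-Bu2O, −20 °C → rt
Reagents that add atoms: zinc bromide, [Zn+2].[Br-].[Br-]
Why: bromine–lithium exchange and transmetalation with ZnBr2 in a THF-free medium give the arylzinc halide in the weakly coordinating solvent that step 24 needs.

Step 24
Reactants: 31 bis(2-O-acetyl-3-O-pivaloyl lactol); 34 [3,4-bis(benzyloxy)phenyl]zinc bromide (6 equiv)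
Product: 36 3-O-pivaloyl-7,3′,4′-tri-O-benzyl-ent-fisetinidol-(4α→6)-3-O-pivaloyl-7,3′,4′-tri-O-benzyl-ent-fisetinidol-(4α→8)-3,5,7,3′,4′-penta-O-benzylcatechin-(6→4β)-3,7,3′,4′-tetra-O-benzyl-ent-fisetinidol, via bis(C2 bromide) 35 (not isolated)
Conditions: Me3SiBr, CH2Cl2, 0 °C → rt, evaporate; 34, toluene/n-Bu2O, rt → 80 °C
Reagents that add atoms: none
Why: Proposed new method: Me3SiBr exchanges each anomeric acetate for bromide; zinc halide then assists loss of bromide from C2 to give an O1-stabilised oxocarbenium ion that the C3 pivalate closes to a cis-fused 1,3-dioxolan-2-ylium ion, and transfer of the aryl group from zinc to C2 on the open face forms the C2–C1′ bond. The closest known reaction is the uncatalysed 1,2-trans C-arylation of 2-O-pivaloyl glycosyl bromides with arylzinc halides; a 2-bromo-3-acyloxychroman is its benzo-fused analogue, whose cation is less stabilised by the aryl ether oxygen but carries only one electron-withdrawing ester and should ionise at least as readily. No ring is closed, since both chroman rings are already present. Each new C2 stereocentre is controlled by the neighbouring C3 pivalate, which forces attack anti to O3 (2β-aryl, 2,3-trans), and in these 3,4-cis rings that face is also anti to the pseudo-axial C4 aryl, so both neighbours direct alike. The step needs 1,2-trans selectivity and attack at C2 in preference to the acyl carbon, secured by participation and by the bulk of the tert-butyl group; the anomeric configuration of 31 is irrelevant because both anomers funnel into the same dioxolanylium ion.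

Step 25
Reactants: 36 bis-pivalate
Product: 37 7,3′,4′-tri-O-benzyl-ent-fisetinidol-(4α→6)-7,3′,4′-tri-O-benzyl-ent-fisetinidol-(4α→8)-3,5,7,3′,4′-penta-O-benzylcatechin-(6→4β)-3,7,3′,4′-tetra-O-benzyl-ent-fisetinidol
Conditions: NaOMe, MeOH/THF, 60 °C
Reagents that add atoms: none
Why: base-catalysed methanolysis (transesterification) of the two hindered pivalates; benzyl ethers and the benzylic C2–O1 bonds are stable to methoxide.

Step 26
Reactants: 37 pentadeca-O-benzyl tetraflavanoid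
Product: 38 ent-fisetinidol-(4α→6)-ent-fisetinidol-(4α→8)-catechin-(6→4β)-ent-fisetinidol (CNP0126838.5)
Conditions: H2 (1 atm), Pd(OH)2/C, THF/MeOH/H2O, rt
Reagents that add atoms: none
Why: hydrogenolysis of all fifteen benzyl ethers over Pd(OH)2 on carbon, the standard last step for benzylated oligoflavanoids; no stereocentre is touched.

**Compound list**

1 | 1-[4-(benzyloxy)-2-hydroxyphenyl]ethanone | CC(=O)c1ccc(OCc2ccccc2)cc1O | starting material
2 | 1-[4-(benzyloxy)-2-(methoxymethoxy)phenyl]ethanone | CC(=O)c1ccc(OCc2ccccc2)cc1OCOC | intermediate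
3 | 3,4-bis(benzyloxy)benzaldehyde | O=Cc1ccc(OCc2ccccc2)c(OCc2ccccc2)c1 | starting material
4 | (E)-1-[4-(benzyloxy)-2-(methoxymethoxy)phenyl]-3-[3,4-bis(benzyloxy)phenyl]prop-2-en-1-one | COCOc1cc(OCc2ccccc2)ccc1C(=O)/C=C/c1ccc(OCc2ccccc2)c(OCc2ccccc2)c1 | intermediate
5 | [4-(benzyloxy)-2-(methoxymethoxy)phenyl][(2S,3R)-3-[3,4-bis(benzyloxy)phenyl]oxiran-2-yl]methanone | COCOc1cc(OCc2ccccc2)ccc1C(=O)[C@H]1O[C@@H]1c1ccc(OCc2ccccc2)c(OCc2ccccc2)c1 | intermediate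
6 | (2S,3S)-7-(benzyloxy)-2-[3,4-bis(benzyloxy)phenyl]-3-hydroxychroman-4-one | O=C1[C@@H](O)[C@H](c2ccc(OCc3ccccc3)c(OCc3ccccc3)c2)Oc2cc(OCc3ccccc3)ccc21 | intermediate
7 | (2S,3R,4S)-7-(benzyloxy)-2-[3,4-bis(benzyloxy)phenyl]chromane-3,4-diol | O[C@H]1c2ccc(OCc3ccccc3)cc2O[C@@H](c2ccc(OCc3ccccc3)c(OCc3ccccc3)c2)[C@@H]1O | intermediate
8 | 3,4-di-O-acetate of 7 (2β-aryl, 3α-OAc, 4β-OAc) | CC(=O)O[C@H]1c2ccc(OCc3ccccc3)cc2O[C@@H](c2ccc(OCc3ccccc3)c(OCc3ccccc3)c2)[C@@H]1OC(C)=O | intermediate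
9 | (+)-catechin, (2R,3S)-2-(3,4-dihydroxyphenyl)chromane-3,5,7-triol | O[C@H]1Cc2c(O)cc(O)cc2O[C@@H]1c1ccc(O)c(O)c1 | starting material
10 | (2R,3S)-5,7-bis(benzyloxy)-2-[3,4-bis(benzyloxy)phenyl]chroman-3-ol | O[C@H]1Cc2c(OCc3ccccc3)cc(OCc3ccccc3)cc2O[C@@H]1c1ccc(OCc3ccccc3)c(OCc3ccccc3)c1 | intermediate
11 | (2R,3S)-5,7-bis(benzyloxy)-2-[3,4-bis(benzyloxy)phenyl]-8-bromochroman-3-ol | O[C@H]1Cc2c(OCc3ccccc3)cc(OCc3ccccc3)c(Br)c2O[C@@H]1c1ccc(OCc3ccccc3)c(OCc3ccccc3)c1 | intermediate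
12 | 3-O-acetyl-7,3′,4′-tri-O-benzyl-ent-fisetinidol-(4β→6)-5,7,3′,4′-tetra-O-benzyl-8-bromocatechin (unit S 2S,3R,4R) | Brc1c(OCc9ccccc9)c([C@H]2c3ccc(OCc9ccccc9)cc3O[C@@H](c3ccc(OCc9ccccc9)c(OCc9ccccc9)c3)[C@@H]2OC(C)=O)c(OCc9ccccc9)c2c1O[C@H](c1ccc(OCc9ccccc9)c(OCc9ccccc9)c1)[C@@H](O)C2 | intermediate
13 | 7,3′,4′-tri-O-benzyl-ent-fisetinidol-(4β→6)-5,7,3′,4′-tetra-O-benzyl-8-bromocatechin | Brc1c(OCc9ccccc9)c([C@H]2c3ccc(OCc9ccccc9)cc3O[C@@H](c3ccc(OCc9ccccc9)c(OCc9ccccc9)c3)[C@@H]2O)c(OCc9ccccc9)c2c1O[C@H](c1ccc(OCc9ccccc9)c(OCc9ccccc9)c1)[C@@H](O)C2 | intermediate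
14 | 3,7,3′,4′-tetra-O-benzyl-ent-fisetinidol-(4β→6)-3,5,7,3′,4′-penta-O-benzyl-8-bromocatechin (D–Br) | Brc1c(OCc9ccccc9)c([C@H]2c3ccc(OCc9ccccc9)cc3O[C@@H](c3ccc(OCc9ccccc9)c(OCc9ccccc9)c3)[C@@H]2OCc9ccccc9)c(OCc9ccccc9)c2c1O[C@H](c1ccc(OCc9ccccc9)c(OCc9ccccc9)c1)[C@@H](OCc9ccccc9)C2 | intermediate
15 | 1-(5-chloro-2,4-dihydroxyphenyl)ethanone | CC(=O)c1cc(Cl)c(O)cc1O | starting material
16 | 1-[4-(benzyloxy)-5-chloro-2-hydroxyphenyl]ethanone | CC(=O)c1cc(Cl)c(OCc2ccccc2)cc1O | intermediate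
17 | 7-(benzyloxy)-6-chloro-4-hydroxy-2H-chromen-2-one | Oc1cc(=O)oc2cc(OCc3ccccc3)c(Cl)cc12 | intermediate
18 | 7-(benzyloxy)-6-chloro-2-oxo-2H-chromen-4-yl 4-methylbenzenesulfonate | Cc1ccc(cc1)S(=O)(=O)Oc1cc(=O)oc2cc(OCc3ccccc3)c(Cl)cc12 | intermediate
19 | D–Li, 8-lithio derivative of 14 | [Li]c1c(OCc9ccccc9)c([C@H]2c3ccc(OCc9ccccc9)cc3O[C@@H](c3ccc(OCc9ccccc9)c(OCc9ccccc9)c3)[C@@H]2OCc9ccccc9)c(OCc9ccccc9)c2c1O[C@H](c1ccc(OCc9ccccc9)c(OCc9ccccc9)c1)[C@@H](OCc9ccccc9)C2 | intermediate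
20 | D–ZnCl, dimer-8-ylzinc chloride | Cl[Zn]c1c(OCc9ccccc9)c([C@H]2c3ccc(OCc9ccccc9)cc3O[C@@H](c3ccc(OCc9ccccc9)c(OCc9ccccc9)c3)[C@@H]2OCc9ccccc9)c(OCc9ccccc9)c2c1O[C@H](c1ccc(OCc9ccccc9)c(OCc9ccccc9)c1)[C@@H](OCc9ccccc9)C2 | intermediate
21 | 7-(benzyloxy)-6-chloro-4-D-2H-chromen-2-one | Clc1cc2c(cc1OCc9ccccc9)oc(=O)cc2c1c(OCc9ccccc9)c([C@H]2c3ccc(OCc9ccccc9)cc3O[C@@H](c3ccc(OCc9ccccc9)c(OCc9ccccc9)c3)[C@@H]2OCc9ccccc9)c(OCc9ccccc9)c2c1O[C@H](c1ccc(OCc9ccccc9)c(OCc9ccccc9)c1)[C@@H](OCc9ccccc9)C2 | intermediate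
22 | 7-(benzyloxy)-4-hydroxy-2H-chromen-2-one | Oc1cc(=O)oc2cc(OCc3ccccc3)ccc12 | intermediate
23 | 7-(benzyloxy)-2-oxo-2H-chromen-4-yl 4-methylbenzenesulfonate | Cc1ccc(cc1)S(=O)(=O)Oc1cc(=O)oc2cc(OCc3ccccc3)ccc12 | intermediate
24 | 7-(benzyloxy)-4-D-6-(4,4,5,5-tetramethyl-1,3,2-dioxaborolan-2-yl)-2H-chromen-2-one | CC1(C)OB(OC1(C)C)c1cc2c(cc1OCc9ccccc9)oc(=O)cc2c1c(OCc9ccccc9)c([C@H]2c3ccc(OCc9ccccc9)cc3O[C@@H](c3ccc(OCc9ccccc9)c(OCc9ccccc9)c3)[C@@H]2OCc9ccccc9)c(OCc9ccccc9)c2c1O[C@H](c1ccc(OCc9ccccc9)c(OCc9ccccc9)c1)[C@@H](OCc9ccccc9)C2 | intermediate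
25 | 7-(benzyloxy)-6-[7-(benzyloxy)-2-oxo-2H-chromen-4-yl]-4-D-2H-chromen-2-one (bis-coumarin) | c9ccccc9COc1ccc2c(c1)oc(=O)cc2c1cc2c(cc1OCc9ccccc9)oc(=O)cc2c1c(OCc9ccccc9)c([C@H]2c3ccc(OCc9ccccc9)cc3O[C@@H](c3ccc(OCc9ccccc9)c(OCc9ccccc9)c3)[C@@H]2OCc9ccccc9)c(OCc9ccccc9)c2c1O[C@H](c1ccc(OCc9ccccc9)c(OCc9ccccc9)c1)[C@@H](OCc9ccccc9)C2 | intermediate
26 | 7-(benzyloxy)-6-[7-(benzyloxy)-2-oxochroman-4-yl]-4-D-chroman-2-one, both C4–H β (4α-aryl) | c9ccccc9COc1ccc2c(c1)OC(=O)C[C@@H]2c1cc2c(cc1OCc9ccccc9)OC(=O)C[C@@H]2c1c(OCc9ccccc9)c([C@H]2c3ccc(OCc9ccccc9)cc3O[C@@H](c3ccc(OCc9ccccc9)c(OCc9ccccc9)c3)[C@@H]2OCc9ccccc9)c(OCc9ccccc9)c2c1O[C@H](c1ccc(OCc9ccccc9)c(OCc9ccccc9)c1)[C@@H](OCc9ccccc9)C2 | intermediate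
27 | 3β,3β-dihydroxy derivative of 26 (3,4-trans in each lactone ring) | c9ccccc9COc1ccc2c(c1)OC(=O)[C@@H](O)[C@@H]2c1cc2c(cc1OCc9ccccc9)OC(=O)[C@@H](O)[C@@H]2c1c(OCc9ccccc9)c([C@H]2c3ccc(OCc9ccccc9)cc3O[C@@H](c3ccc(OCc9ccccc9)c(OCc9ccccc9)c3)[C@@H]2OCc9ccccc9)c(OCc9ccccc9)c2c1O[C@H](c1ccc(OCc9ccccc9)c(OCc9ccccc9)c1)[C@@H](OCc9ccccc9)C2 | intermediate
28 | bis(trifluoromethanesulfonate) of 27 | c9ccccc9COc1ccc2c(c1)OC(=O)[C@@H](OS(=O)(=O)C(F)(F)F)[C@@H]2c1cc2c(cc1OCc9ccccc9)OC(=O)[C@@H](OS(=O)(=O)C(F)(F)F)[C@@H]2c1c(OCc9ccccc9)c([C@H]2c3ccc(OCc9ccccc9)cc3O[C@@H](c3ccc(OCc9ccccc9)c(OCc9ccccc9)c3)[C@@H]2OCc9ccccc9)c(OCc9ccccc9)c2c1O[C@H](c1ccc(OCc9ccccc9)c(OCc9ccccc9)c1)[C@@H](OCc9ccccc9)C2 | intermediate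
29 | 3α,3α-bis(pivaloyloxy) analogue of 26 (3,4-cis in each lactone ring) | c9ccccc9COc1ccc2c(c1)OC(=O)[C@H](OC(=O)C(C)(C)C)[C@@H]2c1cc2c(cc1OCc9ccccc9)OC(=O)[C@H](OC(=O)C(C)(C)C)[C@@H]2c1c(OCc9ccccc9)c([C@H]2c3ccc(OCc9ccccc9)cc3O[C@@H](c3ccc(OCc9ccccc9)c(OCc9ccccc9)c3)[C@@H]2OCc9ccccc9)c(OCc9ccccc9)c2c1O[C@H](c1ccc(OCc9ccccc9)c(OCc9ccccc9)c1)[C@@H](OCc9ccccc9)C2 | intermediate
30 | bis(diisobutylaluminium lactolate) of 29 | c9ccccc9COc1ccc2c(c1)OC(O[Al](CC(C)C)CC(C)C)[C@H](OC(=O)C(C)(C)C)[C@@H]2c1cc2c(cc1OCc9ccccc9)OC(O[Al](CC(C)C)CC(C)C)[C@H](OC(=O)C(C)(C)C)[C@@H]2c1c(OCc9ccccc9)c([C@H]2c3ccc(OCc9ccccc9)cc3O[C@@H](c3ccc(OCc9ccccc9)c(OCc9ccccc9)c3)[C@@H]2OCc9ccccc9)c(OCc9ccccc9)c2c1O[C@H](c1ccc(OCc9ccccc9)c(OCc9ccccc9)c1)[C@@H](OCc9ccccc9)C2 | intermediate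
31 | bis(2-O-acetyl-3-O-pivaloyl lactol) of 29 (C2 anomers; 3α-OPiv; 4α-aryl) | c9ccccc9COc1ccc2c(c1)OC(OC(C)=O)[C@H](OC(=O)C(C)(C)C)[C@@H]2c1cc2c(cc1OCc9ccccc9)OC(OC(C)=O)[C@H](OC(=O)C(C)(C)C)[C@@H]2c1c(OCc9ccccc9)c([C@H]2c3ccc(OCc9ccccc9)cc3O[C@@H](c3ccc(OCc9ccccc9)c(OCc9ccccc9)c3)[C@@H]2OCc9ccccc9)c(OCc9ccccc9)c2c1O[C@H](c1ccc(OCc9ccccc9)c(OCc9ccccc9)c1)[C@@H](OCc9ccccc9)C2 | intermediate
32 | 1,2-bis(benzyloxy)-4-bromobenzene | Brc1ccc(OCc2ccccc2)c(OCc2ccccc2)c1 | starting material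
33 | 3,4-bis(benzyloxy)phenyllithium | [Li]c1ccc(OCc2ccccc2)c(OCc2ccccc2)c1 | intermediate
34 | [3,4-bis(benzyloxy)phenyl]zinc bromide | Br[Zn]c1ccc(OCc2ccccc2)c(OCc2ccccc2)c1 | intermediate
35 | bis(C2 bromide): 31 with Br in place of each OAc | c9ccccc9COc1ccc2c(c1)OC(Br)[C@H](OC(=O)C(C)(C)C)[C@@H]2c1cc2c(cc1OCc9ccccc9)OC(Br)[C@H](OC(=O)C(C)(C)C)[C@@H]2c1c(OCc9ccccc9)c([C@H]2c3ccc(OCc9ccccc9)cc3O[C@@H](c3ccc(OCc9ccccc9)c(OCc9ccccc9)c3)[C@@H]2OCc9ccccc9)c(OCc9ccccc9)c2c1O[C@H](c1ccc(OCc9ccccc9)c(OCc9ccccc9)c1)[C@@H](OCc9ccccc9)C2 | intermediate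
36 | 3-O-pivaloyl-7,3′,4′-tri-O-benzyl-ent-fisetinidol-(4α→6)-3-O-pivaloyl-7,3′,4′-tri-O-benzyl-ent-fisetinidol-(4α→8)-3,5,7,3′,4′-penta-O-benzylcatechin-(6→4β)-3,7,3′,4′-tetra-O-benzyl-ent-fisetinidol | c9ccccc9COc1ccc2c(c1)O[C@@H](c1ccc(OCc9ccccc9)c(OCc9ccccc9)c1)[C@H](OC(=O)C(C)(C)C)[C@@H]2c1cc2c(cc1OCc9ccccc9)O[C@@H](c1ccc(OCc9ccccc9)c(OCc9ccccc9)c1)[C@H](OC(=O)C(C)(C)C)[C@@H]2c1c(OCc9ccccc9)c([C@H]2c3ccc(OCc9ccccc9)cc3O[C@@H](c3ccc(OCc9ccccc9)c(OCc9ccccc9)c3)[C@@H]2OCc9ccccc9)c(OCc9ccccc9)c2c1O[C@H](c1ccc(OCc9ccccc9)c(OCc9ccccc9)c1)[C@@H](OCc9ccccc9)C2 | intermediate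
37 | 7,3′,4′-tri-O-benzyl-ent-fisetinidol-(4α→6)-7,3′,4′-tri-O-benzyl-ent-fisetinidol-(4α→8)-3,5,7,3′,4′-penta-O-benzylcatechin-(6→4β)-3,7,3′,4′-tetra-O-benzyl-ent-fisetinidol | c9ccccc9COc1ccc2c(c1)O[C@@H](c1ccc(OCc9ccccc9)c(OCc9ccccc9)c1)[C@H](O)[C@@H]2c1cc2c(cc1OCc9ccccc9)O[C@@H](c1ccc(OCc9ccccc9)c(OCc9ccccc9)c1)[C@H](O)[C@@H]2c1c(OCc9ccccc9)c([C@H]2c3ccc(OCc9ccccc9)cc3O[C@@H](c3ccc(OCc9ccccc9)c(OCc9ccccc9)c3)[C@@H]2OCc9ccccc9)c(OCc9ccccc9)c2c1O[C@H](c1ccc(OCc9ccccc9)c(OCc9ccccc9)c1)[C@@H](OCc9ccccc9)C2 | intermediate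
38 | ent-fisetinidol-(4α→6)-ent-fisetinidol-(4α→8)-catechin-(6→4β)-ent-fisetinidol (CNP0126838.5; T 2S,3R,4R; M 2S,3R,4S; catechin 2R,3S; S 2S,3R,4R) | Oc1ccc2c(c1)O[C@@H](c1ccc(O)c(O)c1)[C@H](O)[C@@H]2c1cc2c(cc1O)O[C@@H](c1ccc(O)c(O)c1)[C@H](O)[C@@H]2c1c(O)c([C@H]2c3ccc(O)cc3O[C@@H](c3ccc(O)c(O)c3)[C@@H]2O)c(O)c2c1O[C@H](c1ccc(O)c(O)c1)[C@@H](O)C2 | target

**Step count**

Total: 26 steps. Longest linear sequence: 18 steps (1–6, 9–11, 15, 18–22, 24–26).

**Steps most likely to fail**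

Step 24. Arylation at C2 may stall at the more hindered ring of unit M, the bromide may lose HBr to a 4H-chromene, or the arylzinc may add to the dioxolanylium carbon instead of C2. The fallback uses known chemistry and introduces ring B in an open chain before closing the C2–O1 bond. It sets out from 29: the reduction of step 22 is quenched with aqueous potassium sodium tartrate in place of Ac2O to give the free bis(3-O-pivaloyl lactol) F1. Excess aryllithium 33 (THF, −78 → 0 °C) adds to the hydroxy-aldehyde tautomers and cleaves both pivalates, giving the ring-opened bis(1-aryl-1,2-diol) diphenol F2 as carbinol epimers. Camphorsulfonic acid (cat.) in CH2Cl2 then ionises the dibenzyloxybenzylic carbinols and each phenol closes ring C anti to O3, a cyclodehydration known from flavan-3-ol syntheses. This gives diol 37, where the route is rejoined; step 25 is then not needed.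

Step 19. Hydride delivery to C4 of coumarin M, which carries the doubly ortho-substituted catechin ring, may be slow, or the chiral substrate may override the ligand and give poor facial selectivity. The fallback replaces conjugate hydride addition by hydrogenation of the ring-opened acrylates. It sets out from 25: NaOH in MeOH/THF/H2O opens both lactones to the tetrasodium bis[(E)-3,3-diarylacrylate] F3. Asymmetric hydrogenation with [Rh(cod)Cl]2 and Chiraphos (enantiomer chosen for 4α-aryl) under H2 in MeOH, known for ring-opened 4-arylcoumarin salts, gives the tetrasodium bis(3,3-diarylpropanoate) F4. Acidification with aq. HCl and warming with TsOH (cat.) in toluene closes both lactones and returns to 26.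

Step 21. Backside attack at C3 must come from the face of the adjacent C4 aryl group and may be blocked, with elimination to the coumarin or epimerisation of the triflate taking over. The fallback inverts C3 by enolate protonation instead of substitution. It sets out from 27: t-BuMe2SiOTf and 2,6-lutidine give the bis(3β-silyl ether) F5. KN(SiMe3)2 in THF at −78 °C followed by AcOH protonates each α-silyloxy enolate anti to the C4 aryl and gives the C3-epimeric bis(3α-silyl ether) F6. HF·pyridine gives the bis(3α-hydroxy lactone) F7, and Me3CCOCl with DMAP in pyridine returns to 29.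

**Further compounds**

F1 | step 24 | bis(2-hydroxy-3-O-pivaloyl lactol): 31 with OH in place of each OAc | c9ccccc9COc1ccc2c(c1)OC(O)[C@H](OC(=O)C(C)(C)C)[C@@H]2c1cc2c(cc1OCc9ccccc9)OC(O)[C@H](OC(=O)C(C)(C)C)[C@@H]2c1c(OCc9ccccc9)c([C@H]2c3ccc(OCc9ccccc9)cc3O[C@@H](c3ccc(OCc9ccccc9)c(OCc9ccccc9)c3)[C@@H]2OCc9ccccc9)c(OCc9ccccc9)c2c1O[C@H](c1ccc(OCc9ccccc9)c(OCc9ccccc9)c1)[C@@H](OCc9ccccc9)C2
F2 | step 24 | ring-opened bis(1-aryl-1,2-diol) diphenol (C2–O1 bonds of units T and M open; carbinol epimers) | c9ccccc9COc1ccc(c(O)c1)[C@H]([C@@H](O)C(O)c1ccc(OCc9ccccc9)c(OCc9ccccc9)c1)c1cc(c(O)cc1OCc9ccccc9)[C@H]([C@@H](O)C(O)c1ccc(OCc9ccccc9)c(OCc9ccccc9)c1)c1c(OCc9ccccc9)c([C@H]2c3ccc(OCc9ccccc9)cc3O[C@@H](c3ccc(OCc9ccccc9)c(OCc9ccccc9)c3)[C@@H]2OCc9ccccc9)c(OCc9ccccc9)c2c1O[C@H](c1ccc(OCc9ccccc9)c(OCc9ccccc9)c1)[C@@H](OCc9ccccc9)C2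
F3 | step 19 | tetrasodium bis[(E)-3,3-diarylacrylate] from opening of both lactones of 25 (carboxylate cis to the phenoxide ring) | [Na+].[Na+].[Na+].[Na+].c9ccccc9COc1ccc(c([O-])c1)/C(=C\C(=O)[O-])c1cc(c([O-])cc1OCc9ccccc9)/C(=C\C(=O)[O-])c1c(OCc9ccccc9)c([C@H]2c3ccc(OCc9ccccc9)cc3O[C@@H](c3ccc(OCc9ccccc9)c(OCc9ccccc9)c3)[C@@H]2OCc9ccccc9)c(OCc9ccccc9)c2c1O[C@H](c1ccc(OCc9ccccc9)c(OCc9ccccc9)c1)[C@@H](OCc9ccccc9)C2
F4 | step 19 | tetrasodium bis(3,3-diarylpropanoate), benzylic centres as in 26 | [Na+].[Na+].[Na+].[Na+].c9ccccc9COc1ccc(c([O-])c1)[C@H](CC(=O)[O-])c1cc(c([O-])cc1OCc9ccccc9)[C@H](CC(=O)[O-])c1c(OCc9ccccc9)c([C@H]2c3ccc(OCc9ccccc9)cc3O[C@@H](c3ccc(OCc9ccccc9)c(OCc9ccccc9)c3)[C@@H]2OCc9ccccc9)c(OCc9ccccc9)c2c1O[C@H](c1ccc(OCc9ccccc9)c(OCc9ccccc9)c1)[C@@H](OCc9ccccc9)C2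
F5 | step 21 | bis(3β-tert-butyldimethylsilyl ether) of 27 | c9ccccc9COc1ccc2c(c1)OC(=O)[C@@H](O[Si](C)(C)C(C)(C)C)[C@@H]2c1cc2c(cc1OCc9ccccc9)OC(=O)[C@@H](O[Si](C)(C)C(C)(C)C)[C@@H]2c1c(OCc9ccccc9)c([C@H]2c3ccc(OCc9ccccc9)cc3O[C@@H](c3ccc(OCc9ccccc9)c(OCc9ccccc9)c3)[C@@H]2OCc9ccccc9)c(OCc9ccccc9)c2c1O[C@H](c1ccc(OCc9ccccc9)c(OCc9ccccc9)c1)[C@@H](OCc9ccccc9)C2
F6 | step 21 | bis(3α-tert-butyldimethylsilyl ether), C3 epimer of F5 at both lactones | c9ccccc9COc1ccc2c(c1)OC(=O)[C@H](O[Si](C)(C)C(C)(C)C)[C@@H]2c1cc2c(cc1OCc9ccccc9)OC(=O)[C@H](O[Si](C)(C)C(C)(C)C)[C@@H]2c1c(OCc9ccccc9)c([C@H]2c3ccc(OCc9ccccc9)cc3O[C@@H](c3ccc(OCc9ccccc9)c(OCc9ccccc9)c3)[C@@H]2OCc9ccccc9)c(OCc9ccccc9)c2c1O[C@H](c1ccc(OCc9ccccc9)c(OCc9ccccc9)c1)[C@@H](OCc9ccccc9)C2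
F7 | step 21 | bis(3α-hydroxy lactone), C3 epimer of 27 at both lactones | c9ccccc9COc1ccc2c(c1)OC(=O)[C@H](O)[C@@H]2c1cc2c(cc1OCc9ccccc9)OC(=O)[C@H](O)[C@@H]2c1c(OCc9ccccc9)c([C@H]2c3ccc(OCc9ccccc9)cc3O[C@@H](c3ccc(OCc9ccccc9)c(OCc9ccccc9)c3)[C@@H]2OCc9ccccc9)c(OCc9ccccc9)c2c1O[C@H](c1ccc(OCc9ccccc9)c(OCc9ccccc9)c1)[C@@H](OCc9ccccc9)C2
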